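**Assumption:** The target has no stereocentre and its only non-ring alkene carries two identical methyl groups, so the SMILES defines one achiral compound and no stereocontrol is needed.

## Retrosynthetic overview

1. The target comes from its 4'-O-pivalate; the C8 prenyl group comes from a 5-O-prenyl ether by a para-Claisen–Cope shift, which also frees the 5-OH.
2. Ring C (the pyranone) is closed by acid cyclodehydration of a 1-(2,6-dihydroxyaryl)-3-aryl-1,3-diketone; the symmetric ring A allows only one flavone.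
3. Key C–C bond (between the future C3 and C2): intermolecular crossed Claisen condensation of the enolate of 2',6'-dihydroxy-4'-methoxyacetophenone with 2-methoxy-4-(pivaloyloxy)benzoyl chloride.
4. Fragments: phloroacetophenone (4-O-methylation) and 4-hydroxy-2-methoxybenzaldehyde (pivaloylation, Pinnick oxidation, acid chloride).
5. Ring order: rings A and B are bought as aromatics, ring C is formed after the coupling, and the prenyl group is moved onto C8 last.

## Route

Step 1
Reactants: 1 2',4',6'-trihydroxyacetophenone (phloroacetophenone)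
Product: 2 1-(2,6-dihydroxy-4-methoxyphenyl)ethan-1-one
Conditions: Me2SO4 (1.0 equiv), K2CO3 (1.0 equiv), acetone, rt to 40 °C
Reagents that add atoms: dimethyl sulfate, COS(=O)(=O)OC
Why: Williamson O-methylation (SN2) is selective for the 4-OH because it is the only hydroxyl not hydrogen-bonded to the acetyl carbonyl and is the most acidic, the dimethyl ether by-product being separable.

Step 2
Reactants: 3 4-hydroxy-2-methoxybenzaldehyde
Product: 4 4-formyl-3-methoxyphenyl pivalate
Conditions: PivCl (1.1 equiv), Et3N, DMAP (cat.), CH2Cl2, 0 °C to rt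
Reagents that add atoms: pivaloyl chloride, CC(C)(C)C(=O)Cl
Why: DMAP-catalysed O-acylation of the only nucleophilic site gives a hindered aryl ester that tolerates the later oxidising, acidic, thermal and low-temperature strong-base steps and is removed at the end by mild methanolysis.

Step 3
Reactants: 4 4-formyl-3-methoxyphenyl pivalate
Product: 5 2-methoxy-4-(pivaloyloxy)benzoic acid
Conditions: NaClO2, NaH2PO4, 2-methyl-2-butene, t-BuOH/H2O, rt
Reagents that add atoms: sodium chlorite, [Na+].[O-]Cl=O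
Why: Pinnick oxidation converts the aryl aldehyde into the acid at about pH 4, where the pivalate is untouched, with the alkene scavenging the hypochlorous acid formed.

Step 4
Reactants: 5 2-methoxy-4-(pivaloyloxy)benzoic acid
Product: 6 2-methoxy-4-(pivaloyloxy)benzoyl chloride
Conditions: (COCl)2 (1.3 equiv), DMF (cat.), CH2Cl2, 0 °C to rt; evaporate, use crude
Reagents that add atoms: oxalyl chloride, O=C(Cl)C(Cl)=O
Why: Vilsmeier-type activation with oxalyl chloride and catalytic DMF gives the acid chloride with only gaseous by-products and leaves the aryl ester and methyl ether alone.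

Step 5
Reactants: 2 1-(2,6-dihydroxy-4-methoxyphenyl)ethan-1-one; 6 2-methoxy-4-(pivaloyloxy)benzoyl chloride
Product: 8 4-[3-(2,6-dihydroxy-4-methoxyphenyl)-3-oxopropanoyl]-3-methoxyphenyl pivalate, via trilithium enolate trianion 7 (not isolated)
Conditions: 2, LiN(SiMe3)2 (4.0 equiv), THF, −78 to −10 °C; then 6 (1.0 equiv), −78 °C to rt; aq. HCl work-up
Reagents that add atoms: none
Why: Intermolecular crossed Claisen condensation in which the enolate carbon of the trianion, its most nucleophilic site, is C-acylated by the aroyl chloride far faster than the hindered aryl pivalate can react, the fourth equivalent of base absorbing the acidic β-diketone.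

Step 6
Reactants: 8 4-[3-(2,6-dihydroxy-4-methoxyphenyl)-3-oxopropanoyl]-3-methoxyphenyl pivalate
Product: 10 4-(5-hydroxy-7-methoxy-4-oxo-4H-chromen-2-yl)-3-methoxyphenyl pivalate, via 2-hydroxyflavanone hemiketal 9 (not isolated)
Conditions: H2SO4 (cat., 0.5% v/v), AcOH, 95 °C, 1 h
Reagents that add atoms: none
Why: Acid-catalysed cyclodehydration (hemiketal formation, then loss of water) closes ring C, and because the two ortho hydroxyls are equivalent only one flavone can form, while aryl methyl ethers and the pivalate are stable in water-poor acetic acid.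

Step 7
Reactants: 10 4-(5-hydroxy-7-methoxy-4-oxo-4H-chromen-2-yl)-3-methoxyphenyl pivalate
Product: 11 3-methoxy-4-{7-methoxy-5-[(3-methylbut-2-en-1-yl)oxy]-4-oxo-4H-chromen-2-yl}phenyl pivalate
Conditions: prenyl bromide (3 equiv), K2CO3 (3 equiv), dry acetone, reflux, 24 h
Reagents that add atoms: prenyl bromide (1-bromo-3-methylbut-2-ene), CC(C)=CCBr
Why: Williamson etherification of the only free hydroxyl, whose chelation to C4=O slows but does not prevent SN2 attack on the reactive allylic bromide, anhydrous carbonate leaving the pivalate intact.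

Step 8
Reactants: 11 3-methoxy-4-{7-methoxy-5-[(3-methylbut-2-en-1-yl)oxy]-4-oxo-4H-chromen-2-yl}phenyl pivalate
Product: 14 4-[5-hydroxy-7-methoxy-8-(3-methylbut-2-en-1-yl)-4-oxo-4H-chromen-2-yl]-3-methoxyphenyl pivalate, via ortho-dienone 12 (not isolated), via para-dienone 13 (not isolated)
Conditions: Eu(fod)3 (10 mol%; fod = 6,6,7,7,8,8,8-heptafluoro-2,2-dimethyl-3,5-octanedionate), NaHCO3, PhCl, 85 °C
Reagents that add atoms: none
Why: Tandem para-Claisen–Cope rearrangement in which the trivalent europium Lewis acid chelates C4=O and O5, the [3,3] shift puts a 1,1-dimethylallyl group on C6, a second [3,3] (Cope) shift delivers the normal prenyl group to C8, and enolisation restores the aromatic ring and erases the transient sp3 centre.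

Step 9
Reactants: 14 4-[5-hydroxy-7-methoxy-8-(3-methylbut-2-en-1-yl)-4-oxo-4H-chromen-2-yl]-3-methoxyphenyl pivalate
Product: 15 5-hydroxy-2-(4-hydroxy-2-methoxyphenyl)-7-methoxy-8-(3-methylbut-2-en-1-yl)-4H-chromen-4-one
Conditions: K2CO3 (1.5 equiv), MeOH, rt; aq. NH4Cl work-up
Reagents that add atoms: none
Why: Base-mediated transesterification (methanolysis) removes the aryl pivalate under conditions that touch neither the prenyl alkene, the methyl ethers nor the flavone core.

## Compound list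

1 | 2',4',6'-trihydroxyacetophenone | CC(=O)c1c(O)cc(O)cc1O | starting material
2 | 1-(2,6-dihydroxy-4-methoxyphenyl)ethan-1-one | CC(=O)c1c(O)cc(OC)cc1O | intermediate
3 | 4-hydroxy-2-methoxybenzaldehyde | COc1cc(O)ccc1C=O | starting material
4 | 4-formyl-3-methoxyphenyl pivalate | COc1cc(OC(=O)C(C)(C)C)ccc1C=O | intermediate
5 | 2-methoxy-4-(pivaloyloxy)benzoic acid | COc1cc(OC(=O)C(C)(C)C)ccc1C(=O)O | intermediate
6 | 2-methoxy-4-(pivaloyloxy)benzoyl chloride | COc1cc(OC(=O)C(C)(C)C)ccc1C(Cl)=O | intermediate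
7 | trilithium salt (two phenoxides and the enolate) of 1-(2,6-dihydroxy-4-methoxyphenyl)ethan-1-one, not isolated | [Li+].[Li+].[Li+].C=C([O-])c1c([O-])cc(OC)cc1[O-] | intermediate
8 | 4-[3-(2,6-dihydroxy-4-methoxyphenyl)-3-oxopropanoyl]-3-methoxyphenyl pivalate | COc1cc(O)c(C(=O)CC(=O)c2ccc(OC(=O)C(C)(C)C)cc2OC)c(O)c1 | intermediate
9 | 4-(2,5-dihydroxy-7-methoxy-4-oxochroman-2-yl)-3-methoxyphenyl pivalate (racemic hemiketal, not isolated) | COc1cc(OC(=O)C(C)(C)C)ccc1C1(O)CC(=O)c2c(O)cc(OC)cc2O1 | intermediate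
10 | 4-(5-hydroxy-7-methoxy-4-oxo-4H-chromen-2-yl)-3-methoxyphenyl pivalate | COc1cc(OC(=O)C(C)(C)C)ccc1-c1cc(=O)c2c(O)cc(OC)cc2o1 | intermediate
11 | 3-methoxy-4-{7-methoxy-5-[(3-methylbut-2-en-1-yl)oxy]-4-oxo-4H-chromen-2-yl}phenyl pivalate | COc1cc(OC(=O)C(C)(C)C)ccc1-c1cc(=O)c2c(OCC=C(C)C)cc(OC)cc2o1 | intermediate
12 | 3-methoxy-4-[7-methoxy-6-(2-methylbut-3-en-2-yl)-4,5-dioxo-5,6-dihydro-4H-chromen-2-yl]phenyl pivalate (racemic, not isolated) | COc1cc(OC(=O)C(C)(C)C)ccc1C1=CC(=O)C2=C(O1)C=C(OC)C(C(C)(C)C=C)C2=O | intermediate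
13 | 3-methoxy-4-[7-methoxy-8-(3-methylbut-2-en-1-yl)-4,5-dioxo-5,8-dihydro-4H-chromen-2-yl]phenyl pivalate (racemic, not isolated) | COc1cc(OC(=O)C(C)(C)C)ccc1C1=CC(=O)C2=C(O1)C(CC=C(C)C)C(OC)=CC2=O | intermediate
14 | 4-[5-hydroxy-7-methoxy-8-(3-methylbut-2-en-1-yl)-4-oxo-4H-chromen-2-yl]-3-methoxyphenyl pivalate | COc1cc(OC(=O)C(C)(C)C)ccc1-c1cc(=O)c2c(O)cc(OC)c(CC=C(C)C)c2o1 | intermediate
15 | 5-hydroxy-2-(4-hydroxy-2-methoxyphenyl)-7-methoxy-8-(3-methylbut-2-en-1-yl)-4H-chromen-4-one | COc1cc(O)ccc1-c1cc(=O)c2c(O)cc(OC)c(CC=C(C)C)c2o1 | target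

## Step count and risks

Total steps: 9. Longest linear sequence: 8 steps (3 → 4 → 5 → 6 → 8 → 10 → 11 → 14 → 15); the other branch (1 → 2) joins at step 5.

**Step 5 (Claisen C-acylation of the trianion).** The risks are competing O-aroylation of the phenoxides and incomplete conversion. The fallback sets out from 2 and 3 and comes back at 10, replacing the acylation by a Claisen–Schmidt aldol condensation and oxidative ring closure. Compound 2 is mono-protected (MOMCl, i-Pr2NEt, CH2Cl2, 0 °C) to 1-[2-hydroxy-4-methoxy-6-(methoxymethoxy)phenyl]ethan-1-one F1, and 3 is converted in the same way into 2-methoxy-4-(methoxymethoxy)benzaldehyde F2. The two are condensed (KOH, EtOH/H2O, rt) to the chalcone (E)-1-[2-hydroxy-4-methoxy-6-(methoxymethoxy)phenyl]-3-[2-methoxy-4-(methoxymethoxy)phenyl]prop-2-en-1-one F3. I2 (cat.) in DMSO at 120 °C cyclises and dehydrogenates it to 7-methoxy-2-[2-methoxy-4-(methoxymethoxy)phenyl]-5-(methoxymethoxy)-4H-chromen-4-one F4, usually with partial loss of MOM. The crude is treated with HCl in MeOH to give 5-hydroxy-2-(4-hydroxy-2-methoxyphenyl)-7-methoxy-4H-chromen-4-one F5. Pivaloyl chloride (1.05 equiv, Et3N, CH2Cl2, 0 °C) then acylates only the non-chelated 4'-OH to give 10.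

**Step 7 (alkylation of the chelated 5-OH).** The reaction may be sluggish, and long heating with carbonate could begin to cleave the pivalate. The fallback sets out from 2 and comes back at 11, putting the prenyl ether on before the flavone exists. Compound 2 is mono-alkylated (prenyl bromide 1.1 equiv, K2CO3, acetone, reflux; the second OH stays chelated) to 1-{2-hydroxy-4-methoxy-6-[(3-methylbut-2-en-1-yl)oxy]phenyl}ethan-1-one F6. This is condensed with 6 (LiN(SiMe3)2 3 equiv, THF, −78 °C to rt) to 4-(3-{2-hydroxy-4-methoxy-6-[(3-methylbut-2-en-1-yl)oxy]phenyl}-3-oxopropanoyl)-3-methoxyphenyl pivalate F7. Buffered cyclodehydration (NaOAc, AcOH, 100 °C), mild enough for the allylic aryl ether, gives 11.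

**Step 8 (Claisen–Cope shift).** The risks are stopping at the 6-(1,1-dimethylallyl) ortho product, or loss of the prenyl group back to 10 (which can be recycled through step 7). The fallback sets out from 10 and comes back at 14, replacing the sigmatropic route by halogenation and cross-coupling. The 5-OH of 10 is protected (MOMCl, NaH, DMF, 0 °C) to 3-methoxy-4-[7-methoxy-5-(methoxymethoxy)-4-oxo-4H-chromen-2-yl]phenyl pivalate F8. N-iodosuccinimide in DMF at rt iodinates the 5,7-dialkoxy ring at C8, its most reactive position once O5 is alkylated, to give 4-[8-iodo-7-methoxy-5-(methoxymethoxy)-4-oxo-4H-chromen-2-yl]-3-methoxyphenyl pivalate F9. Stille coupling with tributyl(3-methylbut-2-en-1-yl)stannane (Pd(PPh3)4, DMF, 90 °C) gives 3-methoxy-4-[7-methoxy-5-(methoxymethoxy)-8-(3-methylbut-2-en-1-yl)-4-oxo-4H-chromen-2-yl]phenyl pivalate F10. Dilute HCl in MeOH/THF at rt removes the labile peri MOM group to give 14; C8 has no neighbouring free OH, so the prenyl group cannot cyclise.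

## Further compounds

F1 | step 5 | 1-[2-hydroxy-4-methoxy-6-(methoxymethoxy)phenyl]ethan-1-one | CC(=O)c1c(O)cc(OC)cc1OCOC
F2 | step 5 | 2-methoxy-4-(methoxymethoxy)benzaldehyde | COCOc1ccc(C=O)c(OC)c1
F3 | step 5 | (E)-1-[2-hydroxy-4-methoxy-6-(methoxymethoxy)phenyl]-3-[2-methoxy-4-(methoxymethoxy)phenyl]prop-2-en-1-one | COCOc1ccc(/C=C/C(=O)c2c(O)cc(OC)cc2OCOC)c(OC)c1
F4 | step 5 | 7-methoxy-2-[2-methoxy-4-(methoxymethoxy)phenyl]-5-(methoxymethoxy)-4H-chromen-4-one | COCOc1ccc(-c2cc(=O)c3c(OCOC)cc(OC)cc3o2)c(OC)c1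
F5 | step 5 | 5-hydroxy-2-(4-hydroxy-2-methoxyphenyl)-7-methoxy-4H-chromen-4-one | COc1cc(O)ccc1-c1cc(=O)c2c(O)cc(OC)cc2o1
F6 | step 7 | 1-{2-hydroxy-4-methoxy-6-[(3-methylbut-2-en-1-yl)oxy]phenyl}ethan-1-one | CC(=O)c1c(O)cc(OC)cc1OCC=C(C)C
F7 | step 7 | 4-(3-{2-hydroxy-4-methoxy-6-[(3-methylbut-2-en-1-yl)oxy]phenyl}-3-oxopropanoyl)-3-methoxyphenyl pivalate | COc1cc(O)c(C(=O)CC(=O)c2ccc(OC(=O)C(C)(C)C)cc2OC)c(OCC=C(C)C)c1
F8 | step 8 | 3-methoxy-4-[7-methoxy-5-(methoxymethoxy)-4-oxo-4H-chromen-2-yl]phenyl pivalate | COCOc1cc(OC)cc2oc(-c3ccc(OC(=O)C(C)(C)C)cc3OC)cc(=O)c12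
F9 | step 8 | 4-[8-iodo-7-methoxy-5-(methoxymethoxy)-4-oxo-4H-chromen-2-yl]-3-methoxyphenyl pivalate | COCOc1cc(OC)c(I)c2oc(-c3ccc(OC(=O)C(C)(C)C)cc3OC)cc(=O)c12
F10 | step 8 | 3-methoxy-4-[7-methoxy-5-(methoxymethoxy)-8-(3-methylbut-2-en-1-yl)-4-oxo-4H-chromen-2-yl]phenyl pivalate | COCOc1cc(OC)c(CC=C(C)C)c2oc(-c3ccc(OC(=O)C(C)(C)C)cc3OC)cc(=O)c12
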